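## Structural features

The target is a tetracyclic 7,20-epoxyabietane. Ring A (C1–C5, C10) is a cyclohexane with an equatorial acetate at C2 and a gem-dimethyl group at C4. It is trans-fused through C5–C10 to ring B (C5–C10), which is fused through C8–C9 to the aromatic ring C (C8, C9, C11–C14) carrying the 11,12-catechol and the 13-isopropyl group. An O–CH2 bridge (oxygen on C7, C20 on C10) spans ring B as a boat, so that C7, C8, C9, C10, C20 and O form a tetrahydropyran and C7 and C10 are the bridgeheads of a 2-oxabicyclo[2.2.2]octane. There are four stereocentres: C5 and C10 are adjacent (H5 anti to C20), C7 is tied to C10 through the bridge, and C2 is 1,3 to both C4 and C10. The fragile groups are the catechol (air oxidation to the ortho-quinone) and the secondary acetate (base, nucleophiles). As long as the bridge is missing, the C7–O bond is also fragile: it is a para-alkoxybenzylic bond that ionises in acid. Once bridged, it is a bridgehead bond orthogonal to the arene π system and is inert. The real difficulty is the quaternary C10 with its oxymethylene carbon on the face opposite H5 and in a fixed relation to C7; a lesser one is the C2 carbonyl, whose axial face is closed by C20 and the 4β-methyl group. The key step exploits the fact that C10 is β to the C2 oxygen through C1 and is separated from the C7 oxygen by the single carbon C20. A C2 ketone conjugated through C1=C10 therefore makes C10 an acceptor for a CH2 radical carried on the C7 oxygen.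

## Logic of the disconnections

**23 to 21 (through 22), then 21 to 20.** The C11–O bond is cut first, then the O–CH3 bond. The catechol is the most oxidisable part of 23 and is therefore unmasked last. In 21 only one position ortho to the hydroxyl group is free (C11; C13 carries isopropyl), so ortho-oxygenation through 22 is regiochemically unambiguous. The methyl ether is kept as far as 20 because it is the phenol protection that survives the Lewis-acid steps early in the route, so every intermediate is a mono-oxygenated arene. The demand is a demethylation that spares the acetate and the bridge. The bridge is safe because C7–O is a bridgehead bond and C20 is neopentylic, so neither ionisation nor SN2 cleavage is open.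

**20 to 19 to 18.** The acetyl C–O bond and the C2–H bond are cut. C2 is traced back to a ketone because that ketone is what activates C10 in the key step, and no ring A stereocentre other than C5 then has to be carried. The demand is the equatorial (α) alcohol. Hydride can only approach C2 from the α-face and would give the axial alcohol, so a reduction under thermodynamic control is needed.

**18 to 17.** The C10–C20 bond is cut. This removes the quaternary centre and the bridge in one stroke and turns a bridged tetracycle into a flat tricyclic enone with two stereocentres. The demand on the forward step is that a C20 radical adds 6-exo to C10 from the face of the C7 oxygen. For a trans A/B fusion C4 must already lie on that face, so 17 has to be the isomer with C7–O and C4 cis.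

**17 to 16 to 14 and 15.** The O–CH2 bond at the C7 oxygen is cut, after the ester C–O bond. While the bridge is missing, C7–O ionises in acid and C5–H is the γ-hydrogen of an enone. The ether is therefore made by carbenoid O–H insertion from 15 under neutral conditions (retention at C7), and the acid is freed with cold hydroxide, not by acidolysis and not by alkoxide alkylation. The gain is that 14 is a plain secondary alcohol.

**14 to 12 (through 13), then 12 to 11.** The C9–C10 bond is cut, then the C2–N bond. Ring B is closed last and without acid: the aryl anion at C9 (from the bromide) adds to the C10 carbonyl of a vinylogous amide, and hydrolysis moves the carbonyl to C2 and leaves C1=C10. At that point C5 and C7 are both already fixed. Leaving their relation to an equilibration at C5 after ring B exists would be unsafe. In the half-chair of ring B the benzylic oxygen prefers the pseudoaxial position (peri strain with H14), and that is the epimer with C4 on the wrong face. The demands are that bromine–lithium exchange outruns attack on the vinylogous amide, and that the amine sits on the less hindered carbonyl (C2) of 11.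

**11 to 10, then 10 to 7 and 8.** The C1–C10 bond is cut, then the C4–C5 bond. Ring A is opened to the lactone 10 (acylation of the methyl ketone by the lactone carbonyl, which sets the C7 oxygen free) and then to 7 and 8 (conjugate addition that makes quaternary C4). The reason for this order is stereochemical: on the five-membered lactone the acceptor enters C5 anti to the aryl group on C7, and trans on the lactone is the same as C7–O and C4 cis on ring B. C7 thus controls C5 kinetically. The demands are a promoter that does not ionise the benzylic lactone C–O bond and a base that enolises the methyl group and not C5.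

**7 to 5 (through 6), then 5 to 3 and 4.** The C7–H bond is cut, then the C7–C8 bond. The C7 oxygen is the ketone of a Friedel–Crafts succinoylation; it is kept, not reduced away and put back later. Its configuration comes from catalytic asymmetric transfer hydrogenation, so no resolution is needed. The demands are acylation para to methoxy (ortho to bromine) and reagent control of the ketone face.

**3 to 2 to 1.** The benzylic C–H bond and the two C–CH3 bonds of the isopropyl group are cut. The bromine has to sit para to isopropyl (C9), a position that electrophilic substitution of an isopropylanisole does not reach. The pattern is therefore taken from 1, in which bromine and the future isopropyl carbon are already para.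

## Other disconnections considered

**Alternative 1:** The cut goes through both ring B bonds C5–C10 and C6–C7, with ring A closed by the tether. In the forward step the formyl arylacetic acid A1 would be dehydrated with hot acetic anhydride to the benzopyranone A2. The diene termini C10 and C7 of A2 would add the tethered vinyl group in an intramolecular Diels–Alder reaction to give the bridged lactone A3.
- In its favour: two C–C bonds, rings A and B, and the stereocentres C5, C7 and C10 arise in one step. The bridge is present at once. Both catechol oxygens are in place as benzyl ethers, so neither a late arene oxidation nor a Lewis-acid demethylation is needed. C2 is carried as a configured silyl ether. On these four points the alternative is the better plan.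
- Against it: the dienophile is an unactivated vinyl group on a quaternary carbon, so forcing temperatures are needed while A2 is prone to self-addition. Neither the orientation of the tether relative to the lactone bridge (C5 against C20) nor the facial bias from the remote C2 substituent is secured by a strong element. C20 arrives as a carbonyl and must be reduced to CH2 without opening the bridge. A1, a hexasubstituted arene with an α-branched arylacetic acid, is long to make.
- Comparison: structurally it builds far more per step (better). Mechanistically the chosen radical closure is locked by its tether, whereas the pericyclic step is not (chosen plan better). In step count the redox work at C20 and the length of A1 should about cancel the saving at the end (roughly equal).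

**Alternative 2:** The cut is at C9–C10 and C5–C6. In the forward step Pd2(dba)3 with a bulky phosphine and K3PO4 would arylate the ketoester A4 at C10 with the aryl triflate A5. The acetyl methyl group would then condense with the C5 ketone to give the enone ester A6.
- In its favour: it is a convergent union of a ring A piece with the arene. Quaternary C10 is made with C20 already attached, which is the equal of the chosen plan in settling the C10–C20 bond. It needs zerovalent palladium catalysis and no light. The C2 configuration is preset, which is better than a late ketone reduction.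
- Against it: an arylation that creates a quaternary centre beside a ketone flanked by the gem-dimethyl group, with an ortho-acylated triflate, is sterically very demanding. The configuration at C10 rests only on the 1,3-related C2 substituent. The condensation must attack a ketone between two quaternary carbons. After the key step much is still open: C5 (alkene reduction anti to C20), C7 (ketone reduction), the ether bridge (ester to CH2OH, then C7–O formation at an ionisable benzylic centre) and the C11 oxygen.
- Comparison: the chosen plan is better on stereocontrol and on the number of steps after the key step; the alternative is better on convergence.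

**Alternative 3:** The cut is at C5–C10, paid for with the C7–O bond. In the forward step the silyl ketene acetal of the isochromanone A7 (LiN(iPr)2, Me3SiCl) would rearrange on warming through a boat-like [3,3] transition state to the acid A8.
- In its favour: two adjacent stereocentres, including quaternary C10, are set by chirality transfer from the single carbinol centre C7. That centre is as accessible by asymmetric reduction as the C7 centre of the chosen plan. The step is thermal and metal-free, and C20 is attached. In stereocentres per step it is better than the chosen key step, and in reliability of the reaction type it is at least its equal.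
- Against it: the C7–O bond, which the target needs, is spent and must be rebuilt across the new C6=C7 alkene (lactonisation onto C7, then lactone-to-ether reduction). Ring A still needs a metathesis and a regio- and stereoselective oxygenation at C2. The C11 oxygen is still missing.
- Comparison: the chosen plan keeps the C7–O bond from its first appearance and reaches the correct oxidation level at C20 and C2 directly; it is better in step economy and weaker only in what the key step itself creates.

Key step: step 11

**Remarks before the steps**

- α and β are used in the usual abietane sense; the SMILES fix the absolute configuration (2α-acetoxy, 5α-H, 7β-O, 10β-CH2O).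
- The key-step precursor 17 and its product 18 are stereochemically consistent with 23 (C7–O and C4 on one face of ring B, C20 entering on that face) and are used unchanged. Only one locant in the systematic name of 17 is redundant, because abietane already carries the 13-isopropyl group.
- Assumption: RuCl(p-cymene)[(S,S)-TsDPEN] delivers the (S)-carbinol from the ortho-bromoaryl ketone 5 in the same sense as from simple aryl alkyl ketones.

## Route

Step 1
Reactants: 1 methyl 4-bromo-2-methoxybenzoate
Product: 2 2-(4-bromo-2-methoxyphenyl)propan-2-ol
Conditions: MeMgBr (2.5 equiv), THF, 0 °C to rt; aq. NH4Cl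
Reagents that add atoms: methylmagnesium bromide, C[Mg]Br
Why: Double Grignard addition to the aryl ester gives the tertiary benzylic alcohol; the aryl bromide does not exchange with MeMgBr at this temperature.

Step 2
Reactants: 2 2-(4-bromo-2-methoxyphenyl)propan-2-ol
Product: 3 4-bromo-1-isopropyl-2-methoxybenzene
Conditions: Et3SiH (2.5 equiv), CF3CO2H, CH2Cl2, 0 °C to rt
Reagents that add atoms: none
Why: Ionic hydrogenation: the tertiary benzylic cation, stabilised by the ortho-methoxy group, is reduced by silane hydride, which leaves the isopropyl group para to bromine.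

Step 3
Reactants: 3 4-bromo-1-isopropyl-2-methoxybenzene; 4 succinic anhydride
Product: 5 4-(2-bromo-5-isopropyl-4-methoxyphenyl)-4-oxobutanoic acid
Conditions: AlCl3 (2.5 equiv), CH2Cl2, 0 °C to rt; 1 mol/L HCl
Reagents that add atoms: none
Why: Friedel–Crafts acylation para to the methoxy group (C8), the only position activated by it that is not flanked on both sides. It forms C7–C8 and delivers C7 already oxygenated with the bromine at C9.

Step 4
Reactants: 5 4-(2-bromo-5-isopropyl-4-methoxyphenyl)-4-oxobutanoic acid
Product: 7 (S)-5-(2-bromo-5-isopropyl-4-methoxyphenyl)dihydrofuran-2(3H)-one, via hydroxy acid 6 (not isolated)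
Conditions: RuCl(p-cymene)[(S,S)-TsDPEN] (1 mol %), HCO2H–Et3N (5:2), 40 °C; then toluene, 60 °C
Reagents that add atoms: none
Why: Noyori–Ikariya asymmetric transfer hydrogenation of the aryl ketone, a known route from 4-aryl-4-oxobutanoic acids to γ-aryl lactones. The (S,S) catalyst should give the (S)-carbinol 6, which closes to the lactone; this sets C7.

Step 5
Reactants: 7 (S)-5-(2-bromo-5-isopropyl-4-methoxyphenyl)dihydrofuran-2(3H)-one; 8 mesityl oxide (4-methylpent-3-en-2-one)
Product: 10 (3S,5S)-5-(2-bromo-5-isopropyl-4-methoxyphenyl)-3-(2-methyl-4-oxopentan-2-yl)dihydrofuran-2(3H)-one, via silyl ketene acetal 9 (not isolated)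
Conditions: LiN(iPr)2, THF, −78 °C; Me3SiCl; then 8, TiCl4, CH2Cl2, −78 °C; aq. NaHCO3
Reagents that add atoms: chlorotrimethylsilane, C[Si](C)(C)Cl (its silyl group stays only in 9)
Why: Mukaiyama–Michael addition of the ketene silyl acetal to the TiCl4-activated β,β-dimethyl enone forms C4–C5 and the quaternary C4. The acceptor should approach the dihydrofuran face anti to the ortho-bromoaryl group on C7, giving the trans lactone; this sets C5, which becomes cis to the C7 oxygen on ring B.

Step 6
Reactants: 10 (3S,5S)-5-(2-bromo-5-isopropyl-4-methoxyphenyl)-3-(2-methyl-4-oxopentan-2-yl)dihydrofuran-2(3H)-one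
Product: 11 (S)-4-[(S)-2-(2-bromo-5-isopropyl-4-methoxyphenyl)-2-hydroxyethyl]-5,5-dimethylcyclohexane-1,3-dione
Conditions: LiN(SiMe3)2 (2.2 equiv), THF, −78 to 0 °C; aq. NH4Cl
Reagents that add atoms: none
Why: Intramolecular Claisen (Dieckmann-type) acylation: the kinetic methyl enolate attacks the lactone carbonyl (C1–C10, six-membered ring A) and expels the C7 alkoxide, and the diketonate makes it irreversible. The hindered C5–H is not removed and the C7–O bond is not touched, so both centres are kept.

Step 7
Reactants: 11 (S)-4-[(S)-2-(2-bromo-5-isopropyl-4-methoxyphenyl)-2-hydroxyethyl]-5,5-dimethylcyclohexane-1,3-dione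
Product: 12 (S)-6-[(S)-2-(2-bromo-5-isopropyl-4-methoxyphenyl)-2-hydroxyethyl]-5,5-dimethyl-3-(pyrrolidin-1-yl)cyclohex-2-en-1-one
Conditions: pyrrolidine (1.3 equiv), toluene, 80 °C, 4 Å molecular sieves
Reagents that add atoms: pyrrolidine, C1CCNC1
Why: Condensation of the cyclic 1,3-dione with a secondary amine to the vinylogous amide. The amine should go to the less hindered carbonyl (C2) both kinetically and thermodynamically, leaving the C10 carbonyl next to C5 free for the ring closure.

Step 8
Reactants: 12 (S)-6-[(S)-2-(2-bromo-5-isopropyl-4-methoxyphenyl)-2-hydroxyethyl]-5,5-dimethyl-3-(pyrrolidin-1-yl)cyclohex-2-en-1-one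
Product: 14 7β-hydroxy-12-methoxy-20-norabieta-1(10),8,11,13-tetraen-2-one [(9S,10aS)-9-hydroxy-7-isopropyl-6-methoxy-1,1-dimethyl-1,9,10,10a-tetrahydrophenanthren-3(2H)-one], via tertiary carbinol 13 (not isolated)
Conditions: NaH (1.1 equiv), THF, 0 °C; t-BuLi (2.2 equiv), −78 to −30 °C; then aq. AcOH–NaOAc (pH 4.5), rt
Reagents that add atoms: water, O
Why: Parham-type cyclisation: bromine–lithium exchange at C9, then 6-exo-trig addition of the aryllithium to the C10 carbonyl of the vinylogous amide closes ring B (C9–C10). Buffered hydrolysis of 13 in the manner of a Stork–Danheiser transposition gives the C2 ketone with C1=C10. C5 and C7 are spectators, so the cis relation set in steps 4 and 5 is carried into ring B.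

Step 9
Reactants: 14 7β-hydroxy-12-methoxy-20-norabieta-1(10),8,11,13-tetraen-2-one; 15 ethyl diazoacetate
Product: 16 ethyl 2-{[12-methoxy-2-oxo-20-norabieta-1(10),8,11,13-tetraen-7β-yl]oxy}acetate
Conditions: Rh2(OAc)4 (2 mol %), CH2Cl2, rt, slow addition of 15 (3 equiv)
Reagents that add atoms: none
Why: Rhodium-carbenoid O–H insertion into the secondary alcohol forms the O–CH2 bond (the future C20) under neutral conditions, with retention at C7. Neither the acid-labile benzylic C–O bond nor the base-sensitive C5–H is put at risk, and the electron-poor enone alkene is not a carbenoid acceptor.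

Step 10
Reactants: 16 ethyl 2-{[12-methoxy-2-oxo-20-norabieta-1(10),8,11,13-tetraen-7β-yl]oxy}acetate
Product: 17 2-{[12-methoxy-2-oxo-20-norabieta-1(10),8,11,13-tetraen-7β-yl]oxy}acetic acid
Conditions: LiOH (2 equiv), THF–H2O (3:1), 0 °C; then 1 mol/L HCl to pH 4 at 0 °C
Reagents that add atoms: lithium hydroxide, [Li+].[OH-]
Why: Saponification of an α-alkoxy ester is fast at 0 °C, well below the conditions needed to remove the γ-hydrogen at C5. No strong acid is used, so the para-alkoxybenzylic ether stays intact.

Step 11
Reactants: 17 2-{[12-methoxy-2-oxo-20-norabieta-1(10),8,11,13-tetraen-7β-yl]oxy}acetic acid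
Product: 18 7β,20-epoxy-12-methoxyabieta-8,11,13-trien-2-one
Conditions: Ir[dF(CF3)ppy]2(dtbbpy)PF6 (1 mol %), K2HPO4 (1.2 equiv), DMF (0.02 mol/L, degassed), blue LEDs (450 nm), rt
Reagents that add atoms: none
Why: The carboxylate of 17 is oxidised by the excited iridium photocatalyst and loses CO2, leaving a nucleophilic alkoxymethyl radical (C20) on the C7 oxygen. This radical adds to C10, the electron-poor β-carbon of the aryl enone, in a 6-exo-trig closure (ring atoms C7, C8, C9, C10, C20 and O) that bridges ring B as a boat and completes the 2-oxabicyclo[2.2.2]octane. The α-keto radical at C1 is then reduced by the reduced iridium complex and the enolate is protonated to the C2 ketone, so the cycle is redox-neutral. The closest known reaction type is the photoredox decarboxylative Giese addition of α-alkoxy acids to enones, applied here within one molecule. The one new stereocentre, C10, is fixed by the tether: the O–CH2 chain on the β-face of C7 reaches only the β-face of C10, so C20 ends syn to the C7 oxygen. Because C4 was placed on that same face in steps 4 and 5, H5 is anti to C20 and the A/B fusion is trans; H5 also lies on the face away from the radical, which disfavours a 1,5-hydrogen shift from C5. Attack at C10 and not at C1 (a 7-endo closure) follows from polarity matching and ring size. The step also needs the carboxylate to be oxidised in preference to the anisole ring, which its lower oxidation potential should secure, and ring closure to outrun loss of formaldehyde from the radical, which high dilution in a poor hydrogen-donor medium supports.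

Step 12
Reactants: 18 7β,20-epoxy-12-methoxyabieta-8,11,13-trien-2-one
Product: 19 7β,20-epoxy-12-methoxyabieta-8,11,13-trien-2α-ol
Conditions: SmI2 (4 equiv), H2O, Et3N, THF, 0 °C
Reagents that add atoms: none
Why: Electron-transfer reduction of the ketone by SmI2–water–amine passes through a ketyl and a carbanion that settle with oxygen equatorial before protonation, as in dissolving-metal reductions, so the equatorial 2α-alcohol is expected. A hydride reagent would be forced to the α-face by C20 and the 4β-methyl group and would give the axial epimer.

Step 13
Reactants: 19 7β,20-epoxy-12-methoxyabieta-8,11,13-trien-2α-ol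
Product: 20 2α-acetoxy-7β,20-epoxy-12-methoxyabieta-8,11,13-triene
Conditions: Ac2O, pyridine, DMAP (cat.), CH2Cl2, rt
Reagents that add atoms: acetic anhydride, CC(=O)OC(C)=O
Why: Standard acylation of an unhindered equatorial secondary alcohol with retention at C2.

Step 14
Reactants: 20 2α-acetoxy-7β,20-epoxy-12-methoxyabieta-8,11,13-triene
Product: 21 2α-acetoxy-7β,20-epoxyabieta-8,11,13-trien-12-ol
Conditions: BBr3 (3 equiv), CH2Cl2, −78 to 0 °C; MeOH, aq. NaHCO3
Reagents that add atoms: none
Why: Lewis-acid cleavage of the aryl methyl ether by bromide attack on the O-methyl carbon. The bridge cannot follow this path (C7 is a bridgehead whose cation would be orthogonal to the arene, C20 is neopentylic), and a secondary acetate is known to tolerate BBr3 at low temperature.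

Step 15
Reactants: 21 2α-acetoxy-7β,20-epoxyabieta-8,11,13-trien-12-ol
Product: 23 2α-acetoxy-7β,20-epoxyabieta-8,11,13-triene-11,12-diol (target), via ortho-quinone 22 (not isolated)
Conditions: IBX (1.1 equiv), DMF, rt; then aq. Na2S2O4
Reagents that add atoms: 2-iodoxybenzoic acid (IBX), O=C1OI(=O)(O)c2ccccc12
Why: Regioselective ortho-oxygenation of an electron-rich phenol by IBX delivers oxygen to the only free ortho position (C11) and gives quinone 22; dithionite reduces it at once to the catechol. Quinone-methide tautomerism toward C7 is blocked because C7 is a bridgehead.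

## Compound list

1 | methyl 4-bromo-2-methoxybenzoate | COC(=O)c1ccc(Br)cc1OC | starting material
2 | 2-(4-bromo-2-methoxyphenyl)propan-2-ol | COc1cc(Br)ccc1C(C)(C)O | intermediate
3 | 4-bromo-1-isopropyl-2-methoxybenzene | COc1cc(Br)ccc1C(C)C | intermediate
4 | succinic anhydride | O=C1CCC(=O)O1 | starting material
5 | 4-(2-bromo-5-isopropyl-4-methoxyphenyl)-4-oxobutanoic acid | COc1cc(Br)c(C(=O)CCC(=O)O)cc1C(C)C | intermediate
6 | (S)-4-(2-bromo-5-isopropyl-4-methoxyphenyl)-4-hydroxybutanoic acid | COc1cc(Br)c([C@@H](O)CCC(=O)O)cc1C(C)C | intermediate (not isolated)
7 | (S)-5-(2-bromo-5-isopropyl-4-methoxyphenyl)dihydrofuran-2(3H)-one | O=C1CC[C@@H](c2cc(C(C)C)c(OC)cc2Br)O1 | intermediate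
8 | mesityl oxide (4-methylpent-3-en-2-one) | CC(C)=CC(C)=O | starting material
9 | (S)-{[5-(2-bromo-5-isopropyl-4-methoxyphenyl)-4,5-dihydrofuran-2-yl]oxy}trimethylsilane | C[Si](C)(C)OC1=CC[C@@H](c2cc(C(C)C)c(OC)cc2Br)O1 | intermediate (not isolated)
10 | (3S,5S)-5-(2-bromo-5-isopropyl-4-methoxyphenyl)-3-(2-methyl-4-oxopentan-2-yl)dihydrofuran-2(3H)-one (trans lactone) | CC(=O)CC(C)(C)[C@@H]1C[C@@H](c2cc(C(C)C)c(OC)cc2Br)OC1=O | intermediate
11 | (S)-4-[(S)-2-(2-bromo-5-isopropyl-4-methoxyphenyl)-2-hydroxyethyl]-5,5-dimethylcyclohexane-1,3-dione | O=C1CC(=O)CC(C)(C)[C@@H]1C[C@H](O)c1cc(C(C)C)c(OC)cc1Br | intermediate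
12 | (S)-6-[(S)-2-(2-bromo-5-isopropyl-4-methoxyphenyl)-2-hydroxyethyl]-5,5-dimethyl-3-(pyrrolidin-1-yl)cyclohex-2-en-1-one | O=C1C=C(N2CCCC2)CC(C)(C)[C@@H]1C[C@H](O)c1cc(C(C)C)c(OC)cc1Br | intermediate
13 | 12-methoxy-2-(pyrrolidin-1-yl)-20-norabieta-1,8,11,13-tetraene-7β,10-diol (5αH; configuration at C10 immaterial, lost on hydrolysis) | C1(N2CCCC2)=CC3(O)c4cc(OC)c(C(C)C)cc4[C@@H](O)C[C@H]3C(C)(C)C1 | intermediate (not isolated)
14 | 7β-hydroxy-12-methoxy-20-norabieta-1(10),8,11,13-tetraen-2-one (5αH); (9S,10aS)-9-hydroxy-7-isopropyl-6-methoxy-1,1-dimethyl-1,9,10,10a-tetrahydrophenanthren-3(2H)-one | O=C1C=C2c3cc(OC)c(C(C)C)cc3[C@@H](O)C[C@H]2C(C)(C)C1 | intermediate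
15 | ethyl diazoacetate | CCOC(=O)C=[N+]=[N-] | starting material
16 | ethyl 2-{[12-methoxy-2-oxo-20-norabieta-1(10),8,11,13-tetraen-7β-yl]oxy}acetate (5αH) | O=C1C=C2c3cc(OC)c(C(C)C)cc3[C@@H](OCC(=O)OCC)C[C@H]2C(C)(C)C1 | intermediate
17 | 2-{[12-methoxy-2-oxo-20-norabieta-1(10),8,11,13-tetraen-7β-yl]oxy}acetic acid (5αH; key-step precursor) | O=C1C=C2c3cc(OC)c(C(C)C)cc3[C@@H](OCC(=O)O)C[C@H]2C(C)(C)C1 | intermediate
18 | 7β,20-epoxy-12-methoxyabieta-8,11,13-trien-2-one (5αH, 10β-CH2O; key-step product) | O=C1CC(C)(C)[C@@H]2C[C@@H]3OC[C@@]2(C1)c1c3cc(C(C)C)c(OC)c1 | intermediate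
19 | 7β,20-epoxy-12-methoxyabieta-8,11,13-trien-2α-ol | O[C@H]1CC(C)(C)[C@@H]2C[C@@H]3OC[C@@]2(C1)c1c3cc(C(C)C)c(OC)c1 | intermediate
20 | 2α-acetoxy-7β,20-epoxy-12-methoxyabieta-8,11,13-triene | CC(=O)O[C@H]1CC(C)(C)[C@@H]2C[C@@H]3OC[C@@]2(C1)c1c3cc(C(C)C)c(OC)c1 | intermediate
21 | 2α-acetoxy-7β,20-epoxyabieta-8,11,13-trien-12-ol | CC(=O)O[C@H]1CC(C)(C)[C@@H]2C[C@@H]3OC[C@@]2(C1)c1c3cc(C(C)C)c(O)c1 | intermediate
22 | 2α-acetoxy-7β,20-epoxyabieta-8,13-diene-11,12-dione | CC(=O)O[C@H]1CC(C)(C)[C@@H]2C[C@@H]3OC[C@@]2(C1)C1=C3C=C(C(C)C)C(=O)C1=O | intermediate (not isolated)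
23 | 2α-acetoxy-7β,20-epoxyabieta-8,11,13-triene-11,12-diol | CC(=O)O[C@H]1CC(C)(C)[C@@H]2C[C@@H]3OC[C@@]2(C1)c1c3cc(C(C)C)c(O)c1O | target

## Step count and least certain steps

Total: 15 steps. Longest linear sequence: 15 steps (1 to 23); 4, 8 and 15 enter as purchased building blocks.

**Step 11 (key step).** The most likely failure is quenching of the C20 radical before the ring closes, by hydrogen abstraction or by loss of formaldehyde to leave a C7 benzylic radical. The closure is slowed because ring B must leave its half-chair for a boat and give up aryl–enone conjugation; inefficient oxidation of the carboxylate would add to this. The fallback sets out from 17 and changes how the radical is made. Esterification with N-hydroxyphthalimide (N,N'-diisopropylcarbodiimide, DMAP, CH2Cl2) gives the N-acyloxyphthalimide F1. Reductive fragmentation (Ru(bpy)3(PF6)2, Hantzsch ester, iPr2NEt, CH2Cl2, blue light, dilute) releases the same radical at a potential remote from every other group, with a hydrogen donor whose concentration can be kept low. The route is rejoined at 18.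

**Step 5.** The most likely failure is ionisation of the para-methoxybenzylic lactone C–O bond by TiCl4 (erosion of the C7 configuration, ring opening), together with slow addition to the β,β-disubstituted enone. The fallback sets out from 9 and avoids the strong Lewis acid by using a much stronger acceptor. Addition to 2,2-dimethyl-5-(propan-2-ylidene)-1,3-dioxane-4,6-dione (CH2Cl2, rt, if needed Sc(OTf)3, 5 mol %) with the same anti approach gives, after aqueous work-up, the Meldrum's acid adduct F2. Hot aqueous pyridine removes acetone and CO2 to give the lactone acid F3. Oxalyl chloride gives the acid chloride F4, and MeMgBr with Fe(acac)3 (3 mol %, THF, −78 °C) converts it into the methyl ketone. The route is rejoined at 10.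

**Step 8.** The most likely failure is proton transfer to the aryllithium from the C–H next to the vinylogous amide carbonyl, or attack of t-BuLi on the vinylogous amide, faster than ring closure; either returns debrominated open-chain material. The fallback sets out from 12 and closes ring B with palladium. LiAlH4 (THF, 0 °C) followed by dilute aqueous acetic acid transposes the vinylogous amide to the enone F5 (C2 ketone, C1=C10–H). O–H insertion with 15 (Rh2(OAc)4, CH2Cl2) gives the ether ester F6. An intramolecular Mizoroki–Heck reaction (Pd(OAc)2, P(o-tol)3, Et3N, DMF, 100 °C) then arylates C10 in a 6-exo closure, and β-hydride loss through the palladium enolate restores C1=C10. The route is rejoined at 16.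

**Step 12.** The most likely failure is poor facial selectivity: protonation on the open α-face after electron transfer would give the axial 2β-alcohol beside 19. The fallback sets out from 18 and uses the hindrance. NaBH4 (MeOH, 0 °C) attacks C2 from the α-face and gives the axial 2β-alcohol F7. Mitsunobu inversion with acetic acid (PPh3, diisopropyl azodicarboxylate, toluene) then gives the 2α-acetate directly. The route is rejoined at 20.

**Step 14.** The most likely failure is loss of the C2 acetate (bromide attack on the boron-activated ester) while demethylation beside the isopropyl group is slow. The fallback sets out from 18 and removes the methyl group before any acetate exists. BBr3 (CH2Cl2, −78 to 0 °C) gives the phenol ketone F8. SmI2–H2O–Et3N gives the diol F9. Acetic anhydride in pyridine gives the diacetate F10, and pyrrolidine (CH2Cl2, rt) cleaves only the aryl acetate. The route is rejoined at 21.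

## Further compounds

F1 | step 11 | 1,3-dioxoisoindolin-2-yl 2-{[12-methoxy-2-oxo-20-norabieta-1(10),8,11,13-tetraen-7β-yl]oxy}acetate | O=C1C=C2c3cc(OC)c(C(C)C)cc3[C@@H](OCC(=O)ON3C(=O)c4ccccc4C3=O)C[C@H]2C(C)(C)C1
F2 | step 5 | 5-{2-[(3S,5S)-5-(2-bromo-5-isopropyl-4-methoxyphenyl)-2-oxotetrahydrofuran-3-yl]propan-2-yl}-2,2-dimethyl-1,3-dioxane-4,6-dione | CC1(C)OC(=O)C(C(=O)O1)C(C)(C)[C@@H]1C[C@@H](c2cc(C(C)C)c(OC)cc2Br)OC1=O
F3 | step 5 | 3-[(3S,5S)-5-(2-bromo-5-isopropyl-4-methoxyphenyl)-2-oxotetrahydrofuran-3-yl]-3-methylbutanoic acid | OC(=O)CC(C)(C)[C@@H]1C[C@@H](c2cc(C(C)C)c(OC)cc2Br)OC1=O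
F4 | step 5 | 3-[(3S,5S)-5-(2-bromo-5-isopropyl-4-methoxyphenyl)-2-oxotetrahydrofuran-3-yl]-3-methylbutanoyl chloride | ClC(=O)CC(C)(C)[C@@H]1C[C@@H](c2cc(C(C)C)c(OC)cc2Br)OC1=O
F5 | step 8 | (R)-4-[(S)-2-(2-bromo-5-isopropyl-4-methoxyphenyl)-2-hydroxyethyl]-5,5-dimethylcyclohex-2-en-1-one | O=C1C=C[C@@H](C[C@H](O)c2cc(C(C)C)c(OC)cc2Br)C(C)(C)C1
F6 | step 8 | ethyl 2-{(S)-1-(2-bromo-5-isopropyl-4-methoxyphenyl)-2-[(R)-6,6-dimethyl-4-oxocyclohex-2-en-1-yl]ethoxy}acetate | O=C1C=C[C@@H](C[C@H](OCC(=O)OCC)c2cc(C(C)C)c(OC)cc2Br)C(C)(C)C1
F7 | step 12 | 7β,20-epoxy-12-methoxyabieta-8,11,13-trien-2β-ol | O[C@@H]1CC(C)(C)[C@@H]2C[C@@H]3OC[C@@]2(C1)c1c3cc(C(C)C)c(OC)c1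
F8 | step 14 | 12-hydroxy-7β,20-epoxyabieta-8,11,13-trien-2-one | O=C1CC(C)(C)[C@@H]2C[C@@H]3OC[C@@]2(C1)c1c3cc(C(C)C)c(O)c1
F9 | step 14 | 7β,20-epoxyabieta-8,11,13-triene-2α,12-diol | O[C@H]1CC(C)(C)[C@@H]2C[C@@H]3OC[C@@]2(C1)c1c3cc(C(C)C)c(O)c1
F10 | step 14 | 2α,12-diacetoxy-7β,20-epoxyabieta-8,11,13-triene | CC(=O)O[C@H]1CC(C)(C)[C@@H]2C[C@@H]3OC[C@@]2(C1)c1c3cc(C(C)C)c(OC(C)=O)c1
A1 | alternative 1 | (4R)-2-[2,3-bis(benzyloxy)-6-formyl-4-isopropylphenyl]-4-(tert-butyldimethylsilyloxy)-6,6-dimethyloct-7-enoic acid (C2 of the acid not defined; it becomes planar) | OC(=O)C(C[C@@H](O[Si](C)(C)C(C)(C)C)CC(C)(C)C=C)c1c(C=O)cc(C(C)C)c(OCc2ccccc2)c1OCc1ccccc1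
A2 | alternative 1 | 5,6-bis(benzyloxy)-4-[2-(tert-butyldimethylsilyloxy)-4,4-dimethylhex-5-en-1-yl]-7-isopropyl-3H-isochromen-3-one (side chain configured as in A1) | O=C1OC=C2C=C(C(C)C)C(OCc3ccccc3)=C(OCc3ccccc3)C2=C1C[C@@H](O[Si](C)(C)C(C)(C)C)CC(C)(C)C=C
A3 | alternative 1 | 11,12-bis(benzyloxy)-2α-(tert-butyldimethylsilyloxy)-7β,20-epoxyabieta-8,11,13-trien-20-one (carnosol-type 20,7-lactone) | CC(C)(C)[Si](C)(C)O[C@H]1CC(C)(C)[C@@H]2C[C@@H]3OC(=O)[C@@]2(C1)c1c3cc(C(C)C)c(OCc2ccccc2)c1OCc1ccccc1
A4 | alternative 2 | methyl 5-(tert-butyldimethylsilyloxy)-3,3-dimethyl-2-oxocyclohexane-1-carboxylate (silyloxy carbon configured as C2 of A6; C1 epimerisable) | COC(=O)C1C[C@@H](O[Si](C)(C)C(C)(C)C)CC(C)(C)C1=O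
A5 | alternative 2 | 2-acetyl-4-isopropyl-5-methoxyphenyl trifluoromethanesulfonate | CC(=O)c1cc(C(C)C)c(OC)cc1OS(=O)(=O)C(F)(F)F
A6 | alternative 2 | methyl 2α-(tert-butyldimethylsilyloxy)-12-methoxy-7-oxoabieta-5,8,11,13-tetraen-20-oate | COC(=O)[C@]12C[C@@H](O[Si](C)(C)C(C)(C)C)CC(C)(C)C1=CC(=O)c1cc(C(C)C)c(OC)cc21
A7 | alternative 3 | 4-allyl-1-[(E)-3,3-dimethylpenta-1,4-dien-1-yl]-7-isopropyl-6-methoxyisochroman-3-one (C1 configured with oxygen on the β-face of the future ring B; C4 enolised in the step) | O=C1O[C@@H](/C=C/C(C)(C)C=C)c2cc(C(C)C)c(OC)cc2C1CC=C
A8 | alternative 3 | 1-allyl-6-isopropyl-7-methoxy-2-(2-methylbut-3-en-2-yl)-1,2-dihydronaphthalene-1-carboxylic acid | OC(=O)[C@]1(CC=C)[C@H](C(C)(C)C=C)C=Cc2cc(C(C)C)c(OC)cc12
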